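(The data are calculated for substances that don't exist; scatter was added.)

Time stops moving the north-west run long before its last reading, and that looks odd. Between 5.00 h and 8.00 h D gains 5.4 percentage points against 4.7 points for G, as if G were draining into D, yet from 15.0 h to 20.0 h G reads 69.6% and then 70.8%, while D reads 26.7% and then 26.5%.

| flask | E | Q | temperature | remark | time |
|---|---|---|---|---|---|
| north-west | 0.50 M | 15 mM | 0 °C | run made earlier |  |
| Friday's | 0.50 M | 10.0 mM | 0 °C |  | 30 h |
| Tuesday's | 0.80 M | 10.0 mM | 40 °C |  | 8.0 h |

north-west run (percent of the E charged)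

| time / h | G / % | D / % |
|---|---|---|
| 1.00 | 19.4 | 1.6 |
| 3.00 | 51.7 | 10.7 |
| 5.00 | 63.9 | 18.2 |
| 8.00 | 68.6 | 23.6 |
| 10.0 | 69.9 | 25.6 |
| 15.0 | 69.6 | 26.7 |
| 20.0 | 70.8 | 26.5 |

(scatter of a reading: 1 percentage point)

- the earlier runs were read with a standard deviation of 1 percentage point
- the earlier runs do not show what temperature does; that part of a forecast is a guess
- no earlier run changes the charge of Q; that part of a forecast is a guess

- which of the two ends with the higher share of G in all that became G or D ("neither" if they lie within 2 percentage points) (Friday's / Tuesday's / neither)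
- share of G in all that became G or D, Friday's
- share of G in all that became G or D, Tuesday's

A reversible first-order step G ⇌ D, with forward constant kf and back constant kr, clears this up. Once the sum of G and D holds still, the distance of D from its final value shrinks as exp(−(kf + kr)t), and D/G arrives at kf/kr. A one-way step has no back constant and ends without G, which the flat late readings refuse. So the quantity to carry is the end ratio, D over G at rest, the mark of thermodynamic control. The last north-west reading gives 0.374, with the scatter of its readings, and the share of G is then 1/(1 + ratio), or 72.8%. Neither time nor the charge of E appears in that formula. The reckoning therefore gives Friday's flask, at the same temperature, 72.8%, assuming its smaller charge of Q does nothing. Tuesday's flask needs the ratio at 40 °C, which the runs do not show, so this reckoning leaves the choice between the flasks open.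

The forecast gives 70% for Friday's and 76% for Tuesday's, hence Tuesday's, holding that “Tuesday's higher E raises the integrated share”.

The flasks give 72.5% for Friday's and 58.7% for Tuesday's, so Friday's ends higher.

    J → G (k = 0.397 h⁻¹, Ea = 81.0 kJ mol⁻¹)
    G ⇌ D (K = 0.379, k = 0.199 h⁻¹, Ea = 95.0 kJ mol⁻¹, ΔH = 11.0 kJ mol⁻¹)
    E + Q → Z (k = 12.8 M⁻¹ h⁻¹, Ea = 42.0 kJ mol⁻¹)
    E → J (k = 2.92 h⁻¹, Ea = 75.0 kJ mol⁻¹)
    (constants at 0 °C)

Friday's share lies close to the reckoned 72.8%. Tuesday's flask ends with 58.4% G and 41.1% D, an end ratio of 0.704, larger than the north-west 0.374. Its G and D relax with a half-life of 0.413 min, far shorter than its 8.0 h. Carried to the neighbouring flask, which is Tuesday's with 0.0040 M of Q, that ratio gives 58.7%. The neighbour ends at 58.7%.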